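## Structural features

The target is a 2,3-dihydroflavonol: ring A (benzene) is fused through C4a–C8a to ring C (a pyran-4-one), which carries ring B (3-hydroxy-4-methoxyphenyl) at C2 and a hydroxyl at C3. C2 and C3 are adjacent stereocentres, both R, so the aryl group and the hydroxyl are trans and can both lie equatorial. Ring A is fully differentiated: its three oxygens stand in a 1,3,5 pattern as the ring ether O1 on C8a, a methyl ether on C7 and a free, carbonyl-chelated hydroxyl on C5; the prenyl chain sits on C8 between O1 and the 7-methoxyl, and C6 is the only unsubstituted carbon. The fragile parts are the trisubstituted prenyl alkene (acid-induced addition, or cyclisation onto a free ortho phenol), the α-hydroxy ketone with its benzylic C2–O1 bond (ring opening, epimerisation or oxidation to the flavonol under base) and the p-methoxybenzylic C2, which ionises easily under acid. The stereochemistry is the lesser problem, because a trans chalcone epoxide translates directly into the trans C2/C3 pair. The real difficulty is ring A: phloroglucinol-type precursors have equivalent oxygens and equivalent carbons, so three different oxygen substituents and one C-prenyl group can be placed only by long protection sequences that tend to give 6-prenyl/8-prenyl and O-regioisomers. The key step exploits the O–C7–C8(prenyl)–C8a–O array and the C4a–C5(O)–C6 array of ring A: the first maps onto a ketene carbon joined to a prenyl-substituted ynol ether, the second onto the remaining three carbons of an alkoxycyclobutenone, so the ring is assembled with each oxygen already carrying a different group.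

## Logic of the disconnections

22 ⇒ 21. The O–H bond at C5 is traced back to an O–ethyl bond. The 5-oxygen has to stay capped until ring C exists: with both oxygens ortho to the C4 carbonyl free, either could close the pyranone and the 6-prenyl isomer would form beside the 8-prenyl one. The ethyl group is simply the one that arrives with 5. Nothing is gained in skeleton, but the direction of ring closure is secured. The forward step must remove one ethyl ether, helped by chelation to the C4 carbonyl, while two methyl ethers, the prenyl alkene and both stereocentres survive.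

21 ⇒ 19 (through 20). The O1–C2 bond is cut and the two acetal protecting groups are restored. An epoxy ketone stores both stereocentres in one ring: C3 already has its final configuration and C2 is one inversion away. The gain is the loss of ring C and the reduction of two adjacent stereocentres to one trans epoxide. The forward step must free the phenol, open the epoxide at the benzylic carbon in the 6-endo mode with anti attack, avoid 5-exo attack at the α-carbon, and use acid mild enough for the prenyl group.

19 ⇒ 18. Both C–O bonds of the oxirane are cut. All stereochemistry disappears and a planar E-enone remains, so both stereocentres are made in one catalytic event. The demand is face selection by the catalyst on a hindered, twisted aryl enone, and complete chemoselectivity for the electron-poor alkene over the electron-rich prenyl alkene, which calls for a nucleophilic oxidant.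

18 ⇒ 13 + 16 (through 17). The C4–C4a bond between ring A and the carbonyl is cut. This is the most convergent cut: it divides the molecule into a ring A half and a ring B half of similar size, and C4a lies between two oxygens, where an aryl anion forms most easily. The demand is that metalation of 13 occurs at C4a and not at C6 or at the benzylic–allylic CH2, and that 17 adds once, in the 1,2 mode, to the amide of 16.

16 ⇒ 15 ⇒ 14. The Cα=Cβ double bond of 16 is cut to the aldehyde carbon of 15 and a two-carbon phosphonate; the O–CH2 acetal bond of 15 is cut to give 14. Ring B returns to a commercial aldehyde in two routine steps. The olefination must be E-selective, and the acetal must tolerate the organolithium and peroxide steps that follow.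

13 ⇒ 12 ⇒ 11 ⇒ 10. Only oxygen–substituent bonds change: the O–CH2 acetal bond at the future O1 is cut, the O–Si bond is restored, and the O–CH3 bond at the future 7-oxygen is cut. The silyl ether delivered by the ring construction neither directs metalation nor leaves in the final acid step, and the free hydroxyl of 10 must become the 7-methoxyl before the other oxygen is touched. The gain is arrival at the direct product of ring construction with each oxygen already distinct. The demand is that methylation leaves the silyl ether in place, so the two oxygens flanking the prenyl carbon are never exchanged.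

10 ⇒ 4 + 5 (through 6, 7, 8, 9). Three bonds of ring A are cut: C7–C8, C4a–C8a and C6–C7. The cut turns a tetrasubstituted benzene with three different oxygens into two small achiral pieces whose polarity dictates the pattern: the ketene carbon from 5 becomes C7, the prenyl-bearing alkyne carbon of 4 becomes C8, the siloxy carbon becomes C8a, and the ethoxy carbon of 5 becomes C5. The mapping was rechecked atom by atom and is consistent with the substitution pattern of 22. The demand is a regiospecific ketene–ynol ether cycloaddition, and a ring opening of 5 that proceeds at a temperature 4 survives.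

4 ⇒ 1 + 2 (through 3). The O–Si bond and the bond between the two alkyne carbons are cut. The oxygen-bearing alkyne carbon is the ester carbon of 1; the second alkyne carbon, to which the prenyl-bearing CH2 migrates, comes from a one-carbon dihalide. This brings the ynol ether back to a simple ester in one operation. The demand is that carbenoid addition to the ester outruns enolisation of the β,γ-unsaturated ester, and that 2 silylates 3 on oxygen.

## Other disconnections considered

Alternative 1: The cut removes ring A last by breaking C8–C8a and C4a–C5. The pyranone ring with both stereocentres, bromo-dihydropyranone A2, is the dienophile; the doubly oxygenated, prenyl-terminated ketene acetal A3 is the diene. In the forward step A3 would add across the C4a=C8a double bond of A2, with the nucleophilic diene terminus bonding to C8a and the ketene acetal carbon to C4a. Loss of HBr and of methoxytrimethylsilane would aromatise the adduct to dibenzoate A1, which needs only ester cleavage.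
- In its favour: the 5-hydroxyl appears free and chelated at once, so no late dealkylation next to a prenyl group is needed, and no acylation or metalation regiochemistry on ring A arises. On these two points it is better than the chosen plan. Like the chosen plan it builds ring A from acyclic pieces with each oxygen predefined, so on control of the oxygen pattern the two are equal.
- Against it: C8a of A2 is the oxygen-bearing β-carbon of a vinylogous ester, a weak dienophile, and it must bond to the substituted, prenyl-bearing terminus of A3. The cycloaddition is therefore electronically damped and sterically loaded, whereas the chosen step joins a ketene carbon to a strongly nucleophilic ynol ether carbon. A3 is a fully substituted, moisture-sensitive ketene acetal of uncertain geometry. A2 must first be made as a single enantiomer and then carry an epimerisable α-benzoyloxy ketone through heating and elimination; the chosen plan keeps ring construction free of stereocentres and introduces them afterwards.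
- Step economy: the enantioselective preparation of A2 and the double enol silylation to A3 are expected to cost more than the nine-step longest line of the chosen route.

Alternative 2: The cut is the C3–C4 bond. Dialdehyde A5, a ring A benzaldehyde whose ortho oxygen carries an α-aryl acetaldehyde unit, would be closed by a chiral triazolylidene carbene. The carbene converts the aromatic aldehyde into an acyl anion equivalent that adds to the aliphatic aldehyde, giving A4 with ring C closed and the C3 carbinol set. Because the α-aryloxy-α-aryl aldehyde centre epimerises easily, the catalyst could select the C2 configuration dynamically.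
- In its favour: ring C and both stereocentres would come from one catalytic, non-acidic step that the prenyl group should tolerate, and no epoxide with a p-methoxybenzylic carbon has to be handled. In stereochemical economy this is better than the chosen epoxidation–cyclisation pair, and in mildness toward the prenyl group it is at least equal.
- Against it: the aromatic aldehyde is flanked by two alkoxy groups, electron-rich and hindered, while the aliphatic aldehyde is the more electrophilic. The carbene is therefore more likely to form its acyl anion at the wrong carbonyl, which would lead to the isomeric 4-hydroxychroman-3-one. A5 is prone to β-elimination of the phenoxide and is awkward to make. Cis/trans control rests on the catalyst alone, whereas the chosen plan relays it from a trans epoxide.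
- Comparison: this cut does not say how ring A gets its pattern, so the substitution problem that the chosen key step solves remains. The 5-methyl ether of A4 must still be cleaved selectively beside the 7-methyl ether, a task equal to the chosen final step. Step count is expected to be similar or longer once ring A is included.

Alternative 3: The cut is again C4–C4a, but made intramolecularly. Phenol A8 would open glycidic ester A9 at the benzylic carbon. After acetylation and ester hydrolysis, acid A7 would be converted into its mixed trifluoroacetic anhydride, which acylates C4a and closes ring C to A6.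
- In its favour: the tether allows acylation only at C4a, so the regiochemical risk of the chosen metalation step is absent; on that point it is better. The stereocentres originate in the prenyl-free ring B fragment, where the full range of asymmetric oxidations can be used, OsO4-based dihydroxylation included; this is an advantage over the chosen plan, whose enone must be oxidised beside the prenyl alkene. The final ether cleavage concerns a methyl group, which leaves more easily than ethyl.
- Against it: the acylating medium is strongly acidic, and the substrate holds a prenyl alkene on an electron-rich ring and a p-methoxybenzylic aryl ether, so alkene addition, cation cyclisation and ionisation at C2 are to be feared. The activated α-acetoxy acid can epimerise at C3. Opening of A9 by a phenol with clean inversion at a p-methoxybenzylic carbon is uncertain. A8 must be made by selective C-prenylation of a phloroglucinol ether between hydroxyl and methoxyl, the very problem the chosen benzannulation avoids.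
- Comparison: the chosen route forms the same C4–C4a bond by an anionic, acid-free process. In step count the two are expected to be close.

Key step: step 2

Assumption: the SMILES encodes 2R,3R (aryl and hydroxyl trans); the facial sense of the polyleucine epoxidation is taken to be the one established for simple chalcones and should be confirmed on a model enone.

Remark: the two benzannulation partners are kept as 4 and 5. The ethyl group that commercial 5 delivers serves as the mask of the 5-oxygen until ring C is closed, and the triisopropylsilyl group keeps the ynol ether stable.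

## Steps

Step 1
Reactants: 1 ethyl 4-methylpent-3-enoate; 2 triisopropylsilyl chloride
Product: 4 triisopropyl(5-methylhex-4-en-1-ynyloxy)silane, via lithium ynolate 3 (not isolated)
Conditions: CH2Br2, lithium 2,2,6,6-tetramethylpiperidide (from the amine and n-BuLi), THF, −78 °C; n-BuLi, −78 → 0 °C; then 2, −78 °C → rt
Reagents that add atoms: dibromomethane, BrCBr
Why: Kowalski ester homologation: dibromomethyllithium should add to the ester at −78 °C faster than it enolises it, bromine–lithium exchange then triggers the 1,2-shift to ynolate 3, and the bulky chlorosilane 2 silylates 3 on oxygen to give the siloxyalkyne.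

Step 2
Reactants: 4 triisopropyl(5-methylhex-4-en-1-ynyloxy)silane; 5 3-ethoxycyclobut-2-en-1-one
Product: 10 5-ethoxy-2-(3-methylbut-2-enyl)-3-(triisopropylsilyloxy)phenol, via ethoxy vinylketene 6 (not isolated), via vinylcyclobutenone adduct 7 (not isolated), via dienylketene 8 (not isolated), via cyclohexadienone 9 (not isolated)
Conditions: toluene, 80 → 110 °C, sealed tube, 5 added slowly to 4 (1.3 equiv)
Reagents that add atoms: none
Why: Danheiser benzannulation, the closest known reaction being the thermal union of cyclobutenones with siloxyalkynes to give resorcinol monosilyl ethers. Heating opens 5 by 4π electrocyclic cleavage to vinylketene 6, whose ketene carbon is attacked by the nucleophilic β-carbon of ynol ether 4 in a regiospecific [2+2] cycloaddition that gives 7. A second 4π opening gives dienylketene 8, and ring A closes by 6π electrocyclisation (disrotatory, six-membered, C6–C7 bond) to 9, which tautomerises to phenol 10. Three ring bonds form: C7–C8 and C4a–C8a in the cycloaddition and C6–C7 in the electrocyclisation. No stereocentre is created (the one in 7 is lost on ring opening), so only regiochemistry matters, and it is fixed by the polarity match between the electrophilic ketene carbon and the alkyne carbon remote from oxygen. The prenyl carbon therefore ends up next to the new phenol carbon, the siloxy carbon on its other side, and the ethoxy carbon para to prenyl. The bulky silyl group keeps 4 from rearranging, and the neutral, reagent-free conditions leave the prenyl alkene untouched. The ethoxy donor makes 5 a vinylogous ester that should open more slowly than alkyl cyclobutenones, hence the higher final temperature and the slow addition of 5 to an excess of 4.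

Step 3
Reactants: 10 5-ethoxy-2-(3-methylbut-2-enyl)-3-(triisopropylsilyloxy)phenol
Product: 11 [5-ethoxy-3-methoxy-2-(3-methylbut-2-enyl)phenoxy]triisopropylsilane
Conditions: MeI, K2CO3, acetone, 40 °C
Reagents that add atoms: iodomethane, CI
Why: Williamson ether synthesis on the only free phenol; the weak base in acetone should leave the hindered triisopropylsilyl ether in place, so the two oxygens flanking the prenyl carbon stay distinct.

Step 4
Reactants: 11 [5-ethoxy-3-methoxy-2-(3-methylbut-2-enyl)phenoxy]triisopropylsilane
Product: 12 5-ethoxy-3-methoxy-2-(3-methylbut-2-enyl)phenol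
Conditions: n-Bu4NF, THF, 0 °C
Reagents that add atoms: none
Why: Fluoride-mediated desilylation of an aryl silyl ether; the alkyl ethers and the alkene are inert, and the freed hydroxyl is the future O1.

Step 5
Reactants: 12 5-ethoxy-3-methoxy-2-(3-methylbut-2-enyl)phenol
Product: 13 5-ethoxy-1-methoxy-3-(methoxymethoxy)-2-(3-methylbut-2-enyl)benzene
Conditions: MOMCl, i-Pr2NEt, CH2Cl2, 0 °C → rt
Reagents that add atoms: chloromethyl methyl ether, COCCl
Why: Methoxymethyl ether formation (O-alkylation of the phenol under mild base); the acetal directs the metalation of step 8 and is removed by the acid of step 10.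

Step 6
Reactants: 14 isovanillin (3-hydroxy-4-methoxybenzaldehyde)
Product: 15 4-methoxy-3-(methoxymethoxy)benzaldehyde
Conditions: MOMCl, i-Pr2NEt, CH2Cl2, 0 °C → rt
Reagents that add atoms: chloromethyl methyl ether, COCCl
Why: Methoxymethyl ether formation on the ring B phenol, so that it survives the organolithium and the basic peroxide and is released together with the ring A acetal in step 10.

Step 7
Reactants: 15 4-methoxy-3-(methoxymethoxy)benzaldehyde
Product: 16 (E)-N-methoxy-3-[4-methoxy-3-(methoxymethoxy)phenyl]-N-methylprop-2-enamide
Conditions: (EtO)2P(O)CH2C(O)N(OMe)Me, NaH, THF, 0 °C → rt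
Reagents that add atoms: diethyl [2-[methoxy(methyl)amino]-2-oxoethyl]phosphonate, CCOP(=O)(CC(=O)N(C)OC)OCC
Why: Horner–Wadsworth–Emmons olefination with a stabilised phosphonate, which should give the E-cinnamamide and thereby fixes the E-geometry of the later enone.

Step 8
Reactants: 13 5-ethoxy-1-methoxy-3-(methoxymethoxy)-2-(3-methylbut-2-enyl)benzene; 16 (E)-N-methoxy-3-[4-methoxy-3-(methoxymethoxy)phenyl]-N-methylprop-2-enamide
Product: 18 (E)-1-[6-ethoxy-4-methoxy-2-(methoxymethoxy)-3-(3-methylbut-2-enyl)phenyl]-3-[4-methoxy-3-(methoxymethoxy)phenyl]prop-2-en-1-one, via aryllithium 17 (not isolated)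
Conditions: n-BuLi, THF, −20 → 0 °C; then 16, −78 → 0 °C; then H2O
Reagents that add atoms: none
Why: Directed ortho-metalation followed by Weinreb ketone synthesis: C4a lies between the chelating acetal (turned toward C4a by the neighbouring prenyl group) and the ethoxy group and should be lithiated in preference to C6. Aryllithium 17 should add once, in the 1,2 mode, to the N-methoxy-N-methyl amide of 16, and the E-chalcone is released on work-up.

Step 9
Reactants: 18 (E)-1-[6-ethoxy-4-methoxy-2-(methoxymethoxy)-3-(3-methylbut-2-enyl)phenyl]-3-[4-methoxy-3-(methoxymethoxy)phenyl]prop-2-en-1-one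
Product: 19 [6-ethoxy-4-methoxy-2-(methoxymethoxy)-3-(3-methylbut-2-enyl)phenyl]-[(2R,3S)-3-[4-methoxy-3-(methoxymethoxy)phenyl]oxiran-2-yl]methanone
Conditions: poly-L-leucine, urea·H2O2, DBU, THF, rt
Reagents that add atoms: urea–hydrogen peroxide, NC(N)=O.OO
Why: Julia–Colonna asymmetric epoxidation (peptide-controlled Weitz–Scheffer reaction): the hydroperoxide anion adds only to the enone and not to the electron-rich prenyl alkene. The L-configured peptide is expected to deliver the trans (2R,3S)-epoxide, the facial sense known for chalcones, which sets the future C3 as R and the future C2 one inversion away from R.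

Step 10
Reactants: 19 [6-ethoxy-4-methoxy-2-(methoxymethoxy)-3-(3-methylbut-2-enyl)phenyl]-[(2R,3S)-3-[4-methoxy-3-(methoxymethoxy)phenyl]oxiran-2-yl]methanone
Product: 21 (2R,3R)-5-ethoxy-3-hydroxy-2-(3-hydroxy-4-methoxyphenyl)-7-methoxy-8-(3-methylbut-2-enyl)chroman-4-one, via free phenol epoxy ketone 20 (not isolated)
Conditions: HCl (cat.), MeOH–THF, 40 °C
Reagents that add atoms: none
Why: Acid-catalysed acetal cleavage followed by epoxide-opening cyclisation of a 2'-hydroxychalcone epoxide: the freed ring A hydroxyl of 20 attacks the activated epoxide at the benzylic carbon (6-endo, anti), inverting it to 2R, while the 3R carbinol is carried over unchanged. The trans diequatorial product is also the thermodynamically preferred one, and only the oxygen next to the prenyl carbon can close because the other ortho oxygen is still an ethyl ether.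

Step 11
Reactants: 21 (2R,3R)-5-ethoxy-3-hydroxy-2-(3-hydroxy-4-methoxyphenyl)-7-methoxy-8-(3-methylbut-2-enyl)chroman-4-one
Product: 22 (2R,3R)-3,5-dihydroxy-2-(3-hydroxy-4-methoxyphenyl)-7-methoxy-8-(3-methylbut-2-enyl)chroman-4-one
Conditions: BCl3, CH2Cl2, −78 → −20 °C; then H2O
Reagents that add atoms: none
Why: Chelation-assisted ether cleavage: BCl3 bridges the C4 carbonyl and the peri 5-oxygen, and chloride removes the ethyl group, while the non-chelated 7- and 4'-methyl ethers should survive at low temperature. No stereocentre is involved.

## Compound list

1 | ethyl 4-methylpent-3-enoate | CCOC(=O)CC=C(C)C | starting material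
2 | triisopropylsilyl chloride | CC(C)[Si](Cl)(C(C)C)C(C)C | starting material
3 | lithium 5-methylhex-4-en-1-yn-1-olate (lithium ynolate) | [Li+].[O-]C#CCC=C(C)C | intermediate (not isolated)
4 | triisopropyl(5-methylhex-4-en-1-ynyloxy)silane | CC(C)=CCC#CO[Si](C(C)C)(C(C)C)C(C)C | intermediate
5 | 3-ethoxycyclobut-2-en-1-one | CCOC1=CC(=O)C1 | starting material
6 | 3-ethoxybuta-1,3-dien-1-one (ethoxy vinylketene) | CCOC(=C)C=C=O | intermediate (not isolated)
7 | 4-(1-ethoxyethenyl)-2-(3-methylbut-2-enyl)-3-(triisopropylsilyloxy)cyclobut-2-en-1-one (racemic) | CCOC(=C)C1C(=O)C(CC=C(C)C)=C1O[Si](C(C)C)(C(C)C)C(C)C | intermediate (not isolated)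
8 | (3E)-5-ethoxy-2-(3-methylbut-2-enyl)-3-(triisopropylsilyloxy)hexa-1,3,5-trien-1-one (dienylketene) | O=C=C(CC=C(C)C)/C(O[Si](C(C)C)(C(C)C)C(C)C)=C\C(=C)OCC | intermediate (not isolated)
9 | 5-ethoxy-2-(3-methylbut-2-enyl)-3-(triisopropylsilyloxy)cyclohexa-2,4-dien-1-one | CCOC1=CC(O[Si](C(C)C)(C(C)C)C(C)C)=C(CC=C(C)C)C(=O)C1 | intermediate (not isolated)
10 | 5-ethoxy-2-(3-methylbut-2-enyl)-3-(triisopropylsilyloxy)phenol | CCOc1cc(O)c(CC=C(C)C)c(O[Si](C(C)C)(C(C)C)C(C)C)c1 | intermediate
11 | [5-ethoxy-3-methoxy-2-(3-methylbut-2-enyl)phenoxy]triisopropylsilane | CCOc1cc(OC)c(CC=C(C)C)c(O[Si](C(C)C)(C(C)C)C(C)C)c1 | intermediate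
12 | 5-ethoxy-3-methoxy-2-(3-methylbut-2-enyl)phenol | CCOc1cc(O)c(CC=C(C)C)c(OC)c1 | intermediate
13 | 5-ethoxy-1-methoxy-3-(methoxymethoxy)-2-(3-methylbut-2-enyl)benzene | CCOc1cc(OC)c(CC=C(C)C)c(OCOC)c1 | intermediate
14 | isovanillin (3-hydroxy-4-methoxybenzaldehyde) | COc1ccc(C=O)cc1O | starting material
15 | 4-methoxy-3-(methoxymethoxy)benzaldehyde | COCOc1cc(C=O)ccc1OC | intermediate
16 | (E)-N-methoxy-3-[4-methoxy-3-(methoxymethoxy)phenyl]-N-methylprop-2-enamide | CON(C)C(=O)/C=C/c1ccc(OC)c(OCOC)c1 | intermediate
17 | [6-ethoxy-4-methoxy-2-(methoxymethoxy)-3-(3-methylbut-2-enyl)phenyl]lithium | [Li]c1c(OCC)cc(OC)c(CC=C(C)C)c1OCOC | intermediate (not isolated)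
18 | (E)-1-[6-ethoxy-4-methoxy-2-(methoxymethoxy)-3-(3-methylbut-2-enyl)phenyl]-3-[4-methoxy-3-(methoxymethoxy)phenyl]prop-2-en-1-one | CCOc1cc(OC)c(CC=C(C)C)c(OCOC)c1C(=O)/C=C/c1ccc(OC)c(OCOC)c1 | intermediate
19 | [6-ethoxy-4-methoxy-2-(methoxymethoxy)-3-(3-methylbut-2-enyl)phenyl]-[(2R,3S)-3-[4-methoxy-3-(methoxymethoxy)phenyl]oxiran-2-yl]methanone | CCOc1cc(OC)c(CC=C(C)C)c(OCOC)c1C(=O)[C@@H]2O[C@H]2c3ccc(OC)c(OCOC)c3 | intermediate
20 | [6-ethoxy-2-hydroxy-4-methoxy-3-(3-methylbut-2-enyl)phenyl]-[(2R,3S)-3-(3-hydroxy-4-methoxyphenyl)oxiran-2-yl]methanone | CCOc1cc(OC)c(CC=C(C)C)c(O)c1C(=O)[C@@H]2O[C@H]2c3ccc(OC)c(O)c3 | intermediate (not isolated)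
21 | (2R,3R)-5-ethoxy-3-hydroxy-2-(3-hydroxy-4-methoxyphenyl)-7-methoxy-8-(3-methylbut-2-enyl)chroman-4-one | COc1ccc([C@H]2Oc3c(CC=C(C)C)c(OC)cc(OCC)c3C(=O)[C@@H]2O)cc1O | intermediate
22 | (2R,3R)-3,5-dihydroxy-2-(3-hydroxy-4-methoxyphenyl)-7-methoxy-8-(3-methylbut-2-enyl)chroman-4-one | COc1ccc([C@H]2Oc3c(CC=C(C)C)c(OC)cc(O)c3C(=O)[C@@H]2O)cc1O | target

## Step count and least certain steps

Total step count: 11. Longest linear sequence: 9 steps (steps 1, 2, 3, 4, 5, 8, 9, 10, 11, from 1); the two-step branch from 14 (steps 6 and 7) joins in step 8.

Step 2 (key step). The donor-stabilised cyclobutenone may open too slowly. At the temperature then needed, the siloxyalkyne could rearrange, or the ketene could be lost through dimerisation and through acylation of the phenol it has just formed. The fallback sets out from 4 and returns at 7, and so at 10. The same vinylketene 6 is generated at or below room temperature by dehydrochlorination instead of by electrocyclic opening. Commercial ethyl (E)-3-ethoxybut-2-enoate is saponified with LiOH to (E)-3-ethoxybut-2-enoic acid F1, and oxalyl chloride converts this into (E)-3-ethoxybut-2-enoyl chloride F2. Slow addition of F2 to 4 and Et3N in CH2Cl2 releases 6 by 1,4-elimination of HCl in the presence of its trap (ketene–ynol ether [2+2]). Adduct 7 is then warmed in toluene to complete the opening–closure sequence to 10.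

Step 1. Proton transfer from the doubly activated α-position of the β,γ-unsaturated ester to the carbenoid base, followed by migration of the double bond into conjugation, may compete with addition; silylation on carbon is a lesser risk. The fallback sets out from 1 and returns at 3. Reduction with i-Bu2AlH at −78 °C gives 4-methylpent-3-enal F3. Corey–Fuchs olefination (CBr4, PPh3) gives 1,1-dibromo-5-methylhexa-1,4-diene F4. Two equivalents of n-BuLi convert F4 into (5-methylhex-4-en-1-ynyl)lithium F5, which is oxidised in the same flask with t-BuOOLi to ynolate 3 and silylated with 2 as in step 1.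

Step 8. Metalation at the wrong site is the main risk: C6, flanked by ethoxy and methoxy, and the benzylic–allylic CH2 of the prenyl group compete with C4a. Conjugate addition to 16 is a lesser risk. The fallback sets out from 12 and returns at 18; its first step can only reach C4a, the one free position ortho to the hydroxyl. Ortho-specific formylation of the free phenol (MgCl2, Et3N, paraformaldehyde, MeCN, reflux) gives 6-ethoxy-2-hydroxy-4-methoxy-3-(3-methylbut-2-enyl)benzaldehyde F6. MOMCl with i-Pr2NEt gives 6-ethoxy-4-methoxy-2-(methoxymethoxy)-3-(3-methylbut-2-enyl)benzaldehyde F7. MeMgBr gives 1-[6-ethoxy-4-methoxy-2-(methoxymethoxy)-3-(3-methylbut-2-enyl)phenyl]ethanol F8, and Dess–Martin periodinane gives 1-[6-ethoxy-4-methoxy-2-(methoxymethoxy)-3-(3-methylbut-2-enyl)phenyl]ethanone F9. Claisen–Schmidt condensation of F9 with 15 (KOH, EtOH, rt) gives 18.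

Step 9. Facial selectivity may be poor, or conversion slow, because the di-ortho-substituted aryl ketone is twisted out of conjugation and may bind the peptide catalyst badly. The fallback sets out from 18 and returns at 21; it gives up catalyst control. Weitz–Scheffer epoxidation (H2O2, NaOH, MeOH) gives the racemic trans epoxide, that is 19 together with the (2S,3R)-epoxy ketone F10. The conditions of step 10 carry the pair through 20 and the enantiomeric free phenol epoxy ketone F11 to racemic trans material, that is 21 together with the (2S,3S)-flavanonol F12. Preparative chromatography on a chiral stationary phase removes F12 and returns 21.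

Step 10. Several acid-induced processes may compete with the cyclisation: solvolysis of the epoxide by methanol, 1,2-aroyl migration at the p-methoxybenzylic cation (the isoflavone pathway), cyclisation of the freed phenol onto the protonated prenyl alkene, and partial epimerisation at C2. The fallback sets out from 19 and returns at 21; it separates epoxide opening from phenol release. PhCH2SH with SnCl4 at low temperature opens the epoxide at the benzylic carbon to give the protected (2S)-3-benzylsulfanyl-2-hydroxy ketone F13 (the descriptor changes only because sulfur raises the priority of C3). Dilute HCl in MeOH removes the acetals to give the (2S)-3-benzylsulfanyl-2-hydroxy diphenol F14. AgBF4 in CH2Cl2 then activates the sulfide, so the ring A phenol closes ring C under non-protic conditions. The carbinol centre is untouched throughout, and the trans isomer 21 is the expected main product, separable from its C2 epimer.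

Step 11. HCl released when boron binds the two hydroxyls may add across the prenyl alkene. Chloride may attack the ethyl group too slowly. The 4'-methyl ether may be lost through the neighbouring aryloxyborane. The fallback sets out from 21 and returns at 22; it masks the hydroxyls and changes the Lewis acid. Ac2O in pyridine gives the diacetate [(2R,3R)-2-(3-acetoxy-4-methoxyphenyl)-5-ethoxy-7-methoxy-8-(3-methylbut-2-enyl)-4-oxochroman-3-yl] acetate F15. MgI2·OEt2 in toluene–THF at 60 °C removes the ethyl group through the magnesium chelate without releasing protic acid and gives [(2R,3R)-2-(3-acetoxy-4-methoxyphenyl)-5-hydroxy-7-methoxy-8-(3-methylbut-2-enyl)-4-oxochroman-3-yl] acetate F16. Acid-catalysed methanolysis (HCl, MeOH, rt) of the two acetates then gives 22.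

## Further compounds

F1 | step 2 | (E)-3-ethoxybut-2-enoic acid | CCO/C(C)=C/C(O)=O
F2 | step 2 | (E)-3-ethoxybut-2-enoyl chloride | CCO/C(C)=C/C(Cl)=O
F3 | step 1 | 4-methylpent-3-enal | CC(C)=CCC=O
F4 | step 1 | 1,1-dibromo-5-methylhexa-1,4-diene | CC(C)=CCC=C(Br)Br
F5 | step 1 | (5-methylhex-4-en-1-ynyl)lithium | [Li]C#CCC=C(C)C
F6 | step 8 | 6-ethoxy-2-hydroxy-4-methoxy-3-(3-methylbut-2-enyl)benzaldehyde | CCOc1cc(OC)c(CC=C(C)C)c(O)c1C=O
F7 | step 8 | 6-ethoxy-4-methoxy-2-(methoxymethoxy)-3-(3-methylbut-2-enyl)benzaldehyde | CCOc1cc(OC)c(CC=C(C)C)c(OCOC)c1C=O
F8 | step 8 | 1-[6-ethoxy-4-methoxy-2-(methoxymethoxy)-3-(3-methylbut-2-enyl)phenyl]ethanol (racemic) | CCOc1cc(OC)c(CC=C(C)C)c(OCOC)c1C(C)O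
F9 | step 8 | 1-[6-ethoxy-4-methoxy-2-(methoxymethoxy)-3-(3-methylbut-2-enyl)phenyl]ethanone | CCOc1cc(OC)c(CC=C(C)C)c(OCOC)c1C(C)=O
F10 | step 9 | [6-ethoxy-4-methoxy-2-(methoxymethoxy)-3-(3-methylbut-2-enyl)phenyl]-[(2S,3R)-3-[4-methoxy-3-(methoxymethoxy)phenyl]oxiran-2-yl]methanone | CCOc1cc(OC)c(CC=C(C)C)c(OCOC)c1C(=O)[C@H]2O[C@@H]2c3ccc(OC)c(OCOC)c3
F11 | step 9 | [6-ethoxy-2-hydroxy-4-methoxy-3-(3-methylbut-2-enyl)phenyl]-[(2S,3R)-3-(3-hydroxy-4-methoxyphenyl)oxiran-2-yl]methanone | CCOc1cc(OC)c(CC=C(C)C)c(O)c1C(=O)[C@H]2O[C@@H]2c3ccc(OC)c(O)c3
F12 | step 9 | (2S,3S)-5-ethoxy-3-hydroxy-2-(3-hydroxy-4-methoxyphenyl)-7-methoxy-8-(3-methylbut-2-enyl)chroman-4-one | COc1ccc([C@@H]2Oc3c(CC=C(C)C)c(OC)cc(OCC)c3C(=O)[C@H]2O)cc1O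
F13 | step 10 | (2S)-3-benzylsulfanyl-1-[6-ethoxy-4-methoxy-2-(methoxymethoxy)-3-(3-methylbut-2-enyl)phenyl]-2-hydroxy-3-[4-methoxy-3-(methoxymethoxy)phenyl]propan-1-one (C3 epimers) | CCOc1cc(OC)c(CC=C(C)C)c(OCOC)c1C(=O)[C@H](O)C(SCc2ccccc2)c3ccc(OC)c(OCOC)c3
F14 | step 10 | (2S)-3-benzylsulfanyl-1-[6-ethoxy-2-hydroxy-4-methoxy-3-(3-methylbut-2-enyl)phenyl]-2-hydroxy-3-(3-hydroxy-4-methoxyphenyl)propan-1-one (C3 epimers) | CCOc1cc(OC)c(CC=C(C)C)c(O)c1C(=O)[C@H](O)C(SCc2ccccc2)c3ccc(OC)c(O)c3
F15 | step 11 | [(2R,3R)-2-(3-acetoxy-4-methoxyphenyl)-5-ethoxy-7-methoxy-8-(3-methylbut-2-enyl)-4-oxochroman-3-yl] acetate | COc1ccc([C@H]2Oc3c(CC=C(C)C)c(OC)cc(OCC)c3C(=O)[C@@H]2OC(C)=O)cc1OC(C)=O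
F16 | step 11 | [(2R,3R)-2-(3-acetoxy-4-methoxyphenyl)-5-hydroxy-7-methoxy-8-(3-methylbut-2-enyl)-4-oxochroman-3-yl] acetate | COc1ccc([C@H]2Oc3c(CC=C(C)C)c(OC)cc(O)c3C(=O)[C@@H]2OC(C)=O)cc1OC(C)=O
A1 | alternative 1 | (2R,3R)-3-benzoyloxy-2-(3-benzoyloxy-4-methoxyphenyl)-5-hydroxy-7-methoxy-8-(3-methylbut-2-enyl)chroman-4-one | COc1ccc([C@H]2Oc3c(CC=C(C)C)c(OC)cc(O)c3C(=O)[C@@H]2OC(=O)c2ccccc2)cc1OC(=O)c1ccccc1
A2 | alternative 1 | [(2R,3R)-2-(3-benzoyloxy-4-methoxyphenyl)-5-bromo-4-oxo-2,3-dihydropyran-3-yl] benzoate | COc1ccc([C@H]2OC=C(Br)C(=O)[C@@H]2OC(=O)c2ccccc2)cc1OC(=O)c1ccccc1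
A3 | alternative 1 | [(1,3-dimethoxy-7-methylocta-1,3,6-trien-1-yl)oxy]trimethylsilane (double-bond geometry not defined) | COC(O[Si](C)(C)C)=CC(OC)=CCC=C(C)C
A4 | alternative 2 | (2R,3R)-3-hydroxy-5,7-dimethoxy-2-[4-methoxy-3-(methoxymethoxy)phenyl]-8-(3-methylbut-2-enyl)chroman-4-one | COc1ccc([C@H]2Oc3c(CC=C(C)C)c(OC)cc(OC)c3C(=O)[C@@H]2O)cc1OCOC
A5 | alternative 2 | 4,6-dimethoxy-2-[1-[4-methoxy-3-(methoxymethoxy)phenyl]-2-oxoethoxy]-3-(3-methylbut-2-enyl)benzaldehyde (racemic) | COc1cc(OC)c(CC=C(C)C)c(OC(C=O)c2ccc(OC)c(OCOC)c2)c1C=O
A6 | alternative 3 | (2R,3R)-3-acetoxy-2-(3-acetoxy-4-methoxyphenyl)-5,7-dimethoxy-8-(3-methylbut-2-enyl)chroman-4-one | COc1ccc([C@H]2Oc3c(CC=C(C)C)c(OC)cc(OC)c3C(=O)[C@@H]2OC(C)=O)cc1OC(C)=O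
A7 | alternative 3 | (2R,3R)-2-acetoxy-3-(3-acetoxy-4-methoxyphenyl)-3-[3,5-dimethoxy-2-(3-methylbut-2-enyl)phenoxy]propanoic acid | COc1ccc([C@@H](Oc2cc(OC)cc(OC)c2CC=C(C)C)[C@@H](OC(C)=O)C(=O)O)cc1OC(C)=O
A8 | alternative 3 | 3,5-dimethoxy-2-(3-methylbut-2-enyl)phenol | COc1cc(O)c(CC=C(C)C)c(OC)c1
A9 | alternative 3 | methyl (2R,3S)-3-(3-acetoxy-4-methoxyphenyl)oxirane-2-carboxylate | COC(=O)[C@@H]1O[C@H]1c1ccc(OC)c(OC(C)=O)c1
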